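**Plan**

- Retrosynthesis: the two benzoates and the C5/C6 oxygens are taken off first (orthoester acylation, epoxide hydrolysis, directed epoxidation). This leads back to methyl (3R,4R)-3,4-dihydroxycyclohexa-1,5-diene-1-carboxylate, whose ring is then cut at C1–C2 and C3–C4.
- Enabling feature: the C4 oxygen and the exocyclic carbon C7 on C1 are 1,4-related on the ring. C1, C6, C5, C4 with O-4 and C7 (as C=O) are therefore the ring of a 2-pyrone, and C2–C3 is a cis-dioxyethene whose C2 oxygen is a sacrificial leaving group.
- Forward: a Diels–Alder reaction of 3-bromo-2H-pyran-2-one with 2,2-dimethyl-1,3-dioxole closes the carbocycle as a bridged lactone. The bromine (activator) is removed with zinc, the lactone (temporary ring, C7 at the acid oxidation level) is opened, and E1cB loss of the C2 acetal oxygen creates the C1=C2 alkene.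
- Stereochemistry: the endo transition state sets C3–O trans to C4–O. The racemate is resolved by lipase hydrolysis of the diacetate. C5 and C6 follow by substrate control (C4–OH-directed epoxidation, trans opening at allylic C6).
- Endgame: ester reduction, primary benzoylation, and delivery of the second benzoate to C5 through the C4/C5 cyclic orthobenzoate.

Key step: step 1

Assumption: Burkholderia cepacia lipase shows with diacetate 7 its usual preference for the (R)-configured carbinol ester, as with trans-cycloalkane-1,2-diyl diacetates, so the (3R,4R)-enantiomer is the one hydrolysed.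

**Route**

Step 1
Reactants: 1 3-bromo-2H-pyran-2-one; 2 2,2-dimethyl-1,3-dioxole
Product: 3 racemic endo-4-bromo-7,8-(isopropylidenedioxy)-2-oxabicyclo[2.2.2]oct-5-en-3-one
Conditions: 2 (3 equiv), neat, BHT (cat.), sealed tube, 90 °C
Reagents that add atoms: none
Why: Concerted, asynchronous [4+2] cycloaddition in which pyrone C-3 and C-6 bond suprafacially to the two olefinic carbons of the dioxole, so that the ring bonds C1–C2 and C3–C4 of the target form in one event. The closest known reaction type is the thermal Diels–Alder reaction of 3-bromo-2-pyrone with enol ethers, the bromine making the diene reactive below the temperature of CO2 extrusion, so that the lactone bridge is kept. The cyclohexene ring closes by the [4+2] mode onto the pyrone and gives a 2-oxabicyclo[2.2.2]octenone with a cis-fused dioxolane; no ring is closed by a separate cyclisation. Of the four new stereocentres, the two bridgeheads (later C1 and C4) are tied by the O–C(=O) bridge, and the two dioxolane carbons (later C2 and C3) are set by the cis geometry of the dienophile and by the endo transition state, in which the dioxole oxygens lie under the diene and end up anti to the lactone oxygen (the trans C3–O/C4–O relation of the target). The step needs only endo over exo selectivity, because the symmetric dienophile has no regiochemical choice and its C2 oxygen is discarded later; any exo isomer is removed by chromatography. The adduct is racemic and the absolute configuration is selected in step 5.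

Step 2
Reactants: 3 racemic bromo lactone
Product: 4 racemic endo-7,8-(isopropylidenedioxy)-2-oxabicyclo[2.2.2]oct-5-en-3-one
Conditions: Zn dust, AcOH, THF, 23 °C
Reagents that add atoms: none
Why: Reductive dehalogenation of an α-bromo lactone by zinc with protonation by acetic acid should give the bridgehead C–H, whose configuration is fixed by the bicycle, while β-elimination of the acetal oxygen is excluded because it would give a bridgehead alkene.

Step 3
Reactants: 4 racemic lactone acetonide
Product: 6 racemic methyl trans-3,4-dihydroxycyclohexa-1,5-diene-1-carboxylate, via hydroxy ester acetonide 5 (not isolated)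
Conditions: NaOMe (0.2 equiv), MeOH, 0 °C; evaporate; LiN(SiMe3)2 (3.2 equiv), THF, −78 → 0 °C; aq. NH4Cl
Reagents that add atoms: methanol, CO
Why: Methoxide-catalysed transesterification opens the bridged lactone, and the alkoxide/ester-dienolate dianion then expels the β-acetal oxygen on C2 in an E1cB elimination that creates the C1=C2 alkene and, after loss of acetone on work-up, the free C3–OH; C1 epimers and double-bond isomers of 5 converge on the same dienolate, and the C4 alkoxide cannot leave, so C3 and C4 are untouched.

Step 4
Reactants: 6 racemic diol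
Product: 7 racemic methyl trans-3,4-diacetoxycyclohexa-1,5-diene-1-carboxylate
Conditions: Ac2O, pyridine, DMAP (cat.), CH2Cl2, 0 °C
Reagents that add atoms: acetic anhydride, CC(=O)OC(C)=O
Why: Standard DMAP-catalysed acetylation of both secondary alcohols should give the substrate for the enzymatic resolution without touching the base-sensitive diene.

Step 5
Reactants: 7 racemic diacetate
Product: 8 methyl (3R,4R)-3,4-dihydroxycyclohexa-1,5-diene-1-carboxylate
Conditions: Burkholderia cepacia lipase (immobilised), phosphate buffer pH 7.0–MTBE, 30 °C, to about half conversion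
Reagents that add atoms: none
Why: Lipase-catalysed enantioselective hydrolysis (kinetic resolution of a trans-1,2-diol diacetate) should cleave both acetates of the (3R,4R)-enantiomer at neutral pH and leave the (3S,4S)-diacetate, which is separated by chromatography.

Step 6
Reactants: 8 (3R,4R)-diol
Product: 9 methyl (3R,4S,5S,6R)-5,6-epoxy-3,4-dihydroxycyclohex-1-ene-1-carboxylate
Conditions: mCPBA, NaHCO3, CH2Cl2, 0 °C
Reagents that add atoms: 3-chloroperoxybenzoic acid, OOC(=O)c1cccc(Cl)c1
Why: Hydroxyl-directed peracid epoxidation should attack only the C5=C6 alkene (C1=C2 is deactivated by the ester) and deliver oxygen syn to the allylic C4–OH through hydrogen bonding, which sets the C5 oxygen cis to C4–O.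

Step 7
Reactants: 9 epoxy diol ester
Product: 10 (3R,4S,5S,6R)-5,6-epoxy-1-(hydroxymethyl)cyclohex-1-ene-3,4-diol
Conditions: iBu2AlH (5 equiv), THF, −78 → −30 °C; aq. potassium sodium tartrate
Reagents that add atoms: none
Why: 1,2-Reduction of the conjugated ester by the aluminium hydride should give the allylic alcohol at a temperature at which the epoxide and the alkene are not attacked.

Step 8
Reactants: 10 epoxy triol
Product: 11 [(3R,4S,5S,6R)-5,6-epoxy-3,4-dihydroxycyclohex-1-en-1-yl]methyl benzoate
Conditions: BzCl (1.05 equiv), 2,4,6-collidine, CH2Cl2, −40 °C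
Reagents that add atoms: benzoyl chloride, O=C(Cl)c1ccccc1
Why: Kinetically selective acylation with one equivalent of acid chloride at low temperature should esterify the unhindered primary allylic alcohol in preference to the two secondary alcohols.

Step 9
Reactants: 11 epoxy diol monobenzoate
Product: 12 [(3R,4S,5R,6S)-3,4,5,6-tetrahydroxycyclohex-1-en-1-yl]methyl benzoate
Conditions: HClO4 (cat.), THF–H2O 3:1, 0 °C
Reagents that add atoms: water, O
Why: Acid-catalysed hydrolysis of the vinyl epoxide should occur at the allylic C6 with inversion (trans-diaxial opening, assisted by the carbonyl oxygen of the neighbouring C7 benzoate through a six-membered acyloxonium ion that water returns to the primary ester), which sets C6–OH trans to C5–OH.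

Step 10
Reactants: 12 tetrol monobenzoate
Product: 14 [(3R,4S,5R,6S)-5-(benzoyloxy)-3,4,6-trihydroxycyclohex-1-en-1-yl]methyl benzoate (target), via cyclic orthobenzoate 13 (not isolated)
Conditions: PhC(OMe)3, camphorsulfonic acid (cat.), MeCN, 23 °C; then 80% aq. AcOH, 0 → 23 °C
Reagents that add atoms: trimethyl orthobenzoate, COC(OC)(OC)c1ccccc1; water, O
Why: Orthoester-mediated regioselective monoacylation of a cis-diol: only the C4/C5 cis-diol can form the five-membered orthobenzoate, and its acid hydrolysis places the ester on the axial oxygen, which should be C5–O because allylic 1,2-strain with the C1 substituent holds C6–OH pseudoaxial.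

**Compound list**

1 | 3-bromo-2H-pyran-2-one | O=C1OC=CC=C1Br | starting material
2 | 2,2-dimethyl-1,3-dioxole | CC1(C)OC=CO1 | starting material
3 | rac-endo-4-bromo-7,8-(isopropylidenedioxy)-2-oxabicyclo[2.2.2]oct-5-en-3-one; dioxolane oxygens syn to the C5=C6 bridge and anti to the lactone bridge; racemate, the enantiomer that leads to 14 is drawn | O=C1O[C@@H]2C=C[C@@]1(Br)[C@H]3OC(C)(C)O[C@@H]23 | intermediate
4 | rac-endo-7,8-(isopropylidenedioxy)-2-oxabicyclo[2.2.2]oct-5-en-3-one; same relative configuration as 3; racemate | O=C1O[C@@H]2C=C[C@H]1[C@H]3OC(C)(C)O[C@@H]23 | intermediate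
5 | rac-methyl 4-hydroxy-2,3-(isopropylidenedioxy)cyclohex-5-ene-1-carboxylate; CO2Me and 4-OH cis to each other, acetonide on the opposite face; racemate | COC(=O)[C@H]1C=C[C@@H](O)[C@@H]2OC(C)(C)O[C@H]12 | intermediate (not isolated)
6 | rac-methyl trans-3,4-dihydroxycyclohexa-1,5-diene-1-carboxylate; racemate, (3R,4R) drawn | COC(=O)C1=C[C@@H](O)[C@H](O)C=C1 | intermediate
7 | rac-methyl trans-3,4-diacetoxycyclohexa-1,5-diene-1-carboxylate; racemate, (3R,4R) drawn | COC(=O)C1=C[C@@H](OC(C)=O)[C@H](OC(C)=O)C=C1 | intermediate
8 | methyl (3R,4R)-3,4-dihydroxycyclohexa-1,5-diene-1-carboxylate, single enantiomer | COC(=O)C1=C[C@@H](O)[C@H](O)C=C1 | intermediate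
9 | methyl (3R,4S,5S,6R)-5,6-epoxy-3,4-dihydroxycyclohex-1-ene-1-carboxylate; epoxide cis to 4-OH | COC(=O)C1=C[C@@H](O)[C@H](O)[C@@H]2O[C@H]12 | intermediate
10 | (3R,4S,5S,6R)-5,6-epoxy-1-(hydroxymethyl)cyclohex-1-ene-3,4-diol | OCC1=C[C@@H](O)[C@H](O)[C@@H]2O[C@H]12 | intermediate
11 | [(3R,4S,5S,6R)-5,6-epoxy-3,4-dihydroxycyclohex-1-en-1-yl]methyl benzoate | O=C(OCC1=C[C@@H](O)[C@H](O)[C@@H]2O[C@H]12)c1ccccc1 | intermediate
12 | [(3R,4S,5R,6S)-3,4,5,6-tetrahydroxycyclohex-1-en-1-yl]methyl benzoate | O=C(OCC1=C[C@@H](O)[C@H](O)[C@H](O)[C@H]1O)c1ccccc1 | intermediate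
13 | 4,5-O-(α-methoxybenzylidene) cyclic orthoester of 12; orthoester carbon as a mixture of epimers | O=C(OCC1=C[C@@H](O)[C@@H]2OC(OC)(c3ccccc3)O[C@@H]2[C@H]1O)c1ccccc1 | intermediate (not isolated)
14 | [(3R,4S,5R,6S)-5-(benzoyloxy)-3,4,6-trihydroxycyclohex-1-en-1-yl]methyl benzoate | O=C(OCC1=C[C@@H](O)[C@H](O)[C@H](OC(=O)c2ccccc2)[C@H]1O)c1ccccc1 | target

**Step count**

Total: 10 steps. Longest linear sequence: 10 steps (1 → 14).

**Steps most likely to fail**

Step 10. The orthoester may open on the wrong oxygen (ester on C4), or the benzoyl group may migrate between the cis C4 and C5 oxygens, if the half-chair with axial C5–O is not the reacting one. The fallback sets out from 11 and separates the oxygens with protecting groups. Silylation of both alcohols (TBSOTf, 2,6-lutidine, CH2Cl2, −78 °C) should give the bis-silyl ether F1. Opening of the epoxide at the allylic C6 with levulinic acid and Cs2CO3 (0.5 equiv) in DMF at 70 °C should give the C6 levulinate F2, in which C5–OH is the only free hydroxyl. Benzoylation (BzCl, pyridine, DMAP) should give the C5 benzoate F3. Hydrazine acetate in CH2Cl2–MeOH removes the levulinate selectively and should give the bis-silyl ether of the target F4. HF·pyridine in THF then returns to the route at 14.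

Step 3. The strong base may cause dehydration to a hydroxybenzoate (aromatisation), or the alkoxide leaving group may depart too slowly. The fallback sets out from 5, isolated after the methanolysis, and uses a better leaving group with a mild base. Aqueous AcOH (80%, 40 °C) removes the acetonide and should give the triol F5. 1,1'-Carbonyldiimidazole (1 equiv, CH2Cl2, 0 °C) closes the cis-2,3-diol to the cyclic carbonate F6. DBU (CH2Cl2, 0 °C) then triggers the E1cB elimination with the carbonate as leaving group; after loss of CO2 the sequence returns to the route at 6.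

Step 5. The enzyme may discriminate poorly between the enantiomers, or hydrolysis may stall at the monoacetate. The fallback sets out from 6 and omits step 4: preparative chromatography of the racemic diol on a chiral stationary phase (amylose tris(3,5-dimethylphenylcarbamate), supercritical CO2–MeOH) separates the enantiomers and returns to the route at 8. It makes no new compound.

Further compounds
F1 | step 10 | [(3R,4R,5R,6R)-3,4-bis(tert-butyldimethylsilyloxy)-5,6-epoxycyclohex-1-en-1-yl]methyl benzoate | O=C(OCC1=C[C@@H](O[Si](C)(C)C(C)(C)C)[C@H](O[Si](C)(C)C(C)(C)C)[C@@H]2O[C@H]12)c1ccccc1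
F2 | step 10 | 3,4-bis-silyl ether of 12 carrying a levulinate on C6–O and a free C5–OH | O=C(OCC1=C[C@@H](O[Si](C)(C)C(C)(C)C)[C@H](O[Si](C)(C)C(C)(C)C)[C@H](O)[C@H]1OC(=O)CCC(C)=O)c1ccccc1
F3 | step 10 | C5 benzoate of F2 | O=C(OCC1=C[C@@H](O[Si](C)(C)C(C)(C)C)[C@H](O[Si](C)(C)C(C)(C)C)[C@H](OC(=O)c2ccccc2)[C@H]1OC(=O)CCC(C)=O)c1ccccc1
F4 | step 10 | 3,4-bis(tert-butyldimethylsilyl) ether of 14 | O=C(OCC1=C[C@@H](O[Si](C)(C)C(C)(C)C)[C@H](O[Si](C)(C)C(C)(C)C)[C@H](OC(=O)c2ccccc2)[C@H]1O)c1ccccc1
F5 | step 3 | rac-methyl 2,3,4-trihydroxycyclohex-5-ene-1-carboxylate; 2-OH and 3-OH cis, CO2Me and 4-OH on the opposite face | COC(=O)[C@H]1C=C[C@@H](O)[C@H](O)[C@@H]1O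
F6 | step 3 | rac-2,3-O-carbonyl derivative (cyclic carbonate) of F5 | COC(=O)[C@H]1C=C[C@@H](O)[C@@H]2OC(=O)O[C@H]12
F0 | step 5 | none | none
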